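The route rests on cutting the bond between C6 of ring A and the allylic CH2 of the geranyl chain, at the stage of an achiral chromone. C6 is the only ring A carbon ortho to the 5-OH that is hydrogen-bonded to the C4 carbonyl of ring C. Iodine can therefore be placed there alone, and O5 and O7 then flank and stabilise a carbon–zinc bond at C6. In one flask, 6-iodo-5,7-bis(methoxymethoxy)chromone is zincated and joined to commercial geranyl bromide under palladium catalysis, site-specifically and with retention of the E alkene. C2 is set afterwards by rhodium-catalysed asymmetric 1,4-addition of the ring B boronic acid. Only an acidic deprotection follows.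

Key step: step 4

Assumption: the (S)-configured biaryl bisphosphine is taken to induce on the chromone as it does on 2-cyclohexenone (aryl transfer to the Re face of C2, giving 2S); if the sense is opposite, the (R)-ligand is used.

Step 1
Reactants: 1 5,7-dihydroxy-4H-chromen-4-one (5,7-dihydroxychromone)
Product: 2 5-hydroxy-7-(methoxymethoxy)-4H-chromen-4-one
Conditions: MOMCl (1.1 equiv), K2CO3, acetone, 0 °C to rt
Reagents that add atoms: chloromethyl methyl ether (MOMCl), COCCl
Why: Williamson-type O-alkylation is selective because the 7-OH is the most acidic phenol (vinylogous acid of the C4 carbonyl), while the 5-OH is held in a hydrogen bond to that carbonyl and stays free.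

Step 2
Reactants: 2 5-hydroxy-7-(methoxymethoxy)-4H-chromen-4-one
Product: 3 5-hydroxy-6-iodo-7-(methoxymethoxy)-4H-chromen-4-one
Conditions: NIS (1.05 equiv), DMF, rt, dark
Reagents that add atoms: N-iodosuccinimide, O=C1CCC(=O)N1I
Why: Electrophilic aromatic iodination under neutral conditions goes ortho to the only free phenol, the chelated 5-OH, so iodine should enter at C6 and not at C8, as known for 5-hydroxy-7-alkoxyflavones.

Step 3
Reactants: 3 5-hydroxy-6-iodo-7-(methoxymethoxy)-4H-chromen-4-one
Product: 4 6-iodo-5,7-bis(methoxymethoxy)-4H-chromen-4-one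
Conditions: NaH, MOMCl, DMF, 0 °C to rt
Reagents that add atoms: chloromethyl methyl ether (MOMCl), COCCl
Why: Full deprotonation breaks the hydrogen bond and the sodium phenoxide undergoes Williamson-type alkylation, which removes the acidic proton before the organozinc step and the chelating phenol before the rhodium step.

Step 4
Reactants: 4 6-iodo-5,7-bis(methoxymethoxy)-4H-chromen-4-one; 5 geranyl bromide, (2E)-1-bromo-3,7-dimethylocta-2,6-diene
Product: 7 6-[(2E)-3,7-dimethylocta-2,6-dienyl]-5,7-bis(methoxymethoxy)-4H-chromen-4-one, via arylzinc iodide 6 (not isolated)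
Conditions: Zn dust, LiCl, THF, 50 °C; solution decanted from excess Zn; then 5, Pd(PPh3)4 (3 mol %), THF, 0 to 25 °C
Reagents that add atoms: none
Why: LiCl-promoted direct insertion of zinc into the carbon–iodine bond at C6, helped by coordination to the two flanking methoxymethoxy oxygens on C5 and C7 (directed ortho insertion), gives arylzinc iodide 6, which is too mild a nucleophile to attack C2 or C4 of the pyranone ring C. Zerovalent palladium ionises 5 to an η3-geranyl palladium bromide that keeps the alkene geometry, 6 transfers its aryl group to palladium, and reductive elimination at the unsubstituted allyl terminus forms the bond from C6 to the geranyl CH2. The closest known reaction type is the Negishi coupling of aryl- and alkenylzinc reagents with geranyl and neryl halides, which is regio- and stereospecific. No ring is closed and no stereocentre is formed in this step. Site selectivity on ring A (C6 against C8) is secured because the metal can only sit where iodine was placed, linear against branched coupling by the steric gap between the CH2 terminus and the fully substituted terminus of the allyl ligand, and E retention because syn/anti exchange would need a σ-bond from palladium to that tertiary carbon.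

Step 5
Reactants: 8 2,3-dimethoxyphenol
Product: 9 1,2-dimethoxy-3-(methoxymethoxy)benzene
Conditions: NaH, MOMCl, THF/DMF, 0 °C to rt
Reagents that add atoms: chloromethyl methyl ether (MOMCl), COCCl
Why: Williamson-type alkylation of the sodium phenoxide masks the future 3'-OH with the same acid-labile group used on ring A.

Step 6
Reactants: 9 1,2-dimethoxy-3-(methoxymethoxy)benzene
Product: 11 [3,4-dimethoxy-5-(methoxymethoxy)phenyl]boronic acid, via aryl pinacol boronate 10 (not isolated)
Conditions: [Ir(OMe)(cod)]2 (1.5 mol %), dtbpy (3 mol %), B2pin2 (0.55 equiv), THF, 80 °C; then NaIO4, NH4OAc, acetone/H2O, rt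
Reagents that add atoms: bis(pinacolato)diboron, CC1(C)OB(OC1(C)C)B1OC(C)(C)C(C)(C)O1; water, O
Why: Sterically controlled iridium-catalysed C–H borylation attacks the only C–H bond of the 1,2,3-trisubstituted ring that has no ortho substituent (C5), and periodate cleavage of the released pinacol drives hydrolysis to the boronic acid under near-neutral conditions that spare the MOM ether.

Step 7
Reactants: 7 6-[(2E)-3,7-dimethylocta-2,6-dienyl]-5,7-bis(methoxymethoxy)-4H-chromen-4-one; 11 [3,4-dimethoxy-5-(methoxymethoxy)phenyl]boronic acid
Product: 12 (2S)-2-[3,4-dimethoxy-5-(methoxymethoxy)phenyl]-6-[(2E)-3,7-dimethylocta-2,6-dienyl]-5,7-bis(methoxymethoxy)chroman-4-one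
Conditions: [RhCl(C2H4)2]2 (2.5 mol %), (S)-MeO-F12-BIPHEP (5.5 mol %), KOH (10 mol %), toluene/H2O, 25 °C
Reagents that add atoms: none
Why: In this Hayashi–Miyaura asymmetric 1,4-addition the aryl–rhodium species carrying the (S)-bisphosphine inserts the C2=C3 bond from the Re face of C2, which sets 2S under ligand control, while the low temperature holds back 1,2-addition and base-induced ring opening and the trisubstituted geranyl alkenes are too poor as ligands to interfere.

Step 8
Reactants: 12 (2S)-2-[3,4-dimethoxy-5-(methoxymethoxy)phenyl]-6-[(2E)-3,7-dimethylocta-2,6-dienyl]-5,7-bis(methoxymethoxy)chroman-4-one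
Product: 13 (2S)-6-[(2E)-3,7-dimethylocta-2,6-dienyl]-5,7-dihydroxy-2-(3-hydroxy-4,5-dimethoxyphenyl)chroman-4-one (target)
Conditions: HCl (1.25 M in MeOH), 40 °C
Reagents that add atoms: none
Why: Acid-catalysed transacetalisation with methanol removes all three MOM groups; flavanones racemise through base-induced ring opening and not under this mild acid, and the moderate temperature should avoid cyclisation of the geranyl chain onto O5 or O7.

Compound list
1 | 5,7-dihydroxy-4H-chromen-4-one | O=c1ccoc2cc(O)cc(O)c12 | starting material
2 | 5-hydroxy-7-(methoxymethoxy)-4H-chromen-4-one | O=c1ccoc2cc(OCOC)cc(O)c12 | intermediate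
3 | 5-hydroxy-6-iodo-7-(methoxymethoxy)-4H-chromen-4-one | O=c1ccoc2cc(OCOC)c(I)c(O)c12 | intermediate
4 | 6-iodo-5,7-bis(methoxymethoxy)-4H-chromen-4-one | O=c1ccoc2cc(OCOC)c(I)c(OCOC)c12 | intermediate
5 | geranyl bromide, (2E)-1-bromo-3,7-dimethylocta-2,6-diene | BrC/C=C(\C)CCC=C(C)C | starting material
6 | [5,7-bis(methoxymethoxy)-4-oxo-4H-chromen-6-yl]zinc iodide | O=c1ccoc2cc(OCOC)c([Zn]I)c(OCOC)c12 | intermediate
7 | 6-[(2E)-3,7-dimethylocta-2,6-dienyl]-5,7-bis(methoxymethoxy)-4H-chromen-4-one | O=c1ccoc2cc(OCOC)c(C/C=C(\C)CCC=C(C)C)c(OCOC)c12 | intermediate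
8 | 2,3-dimethoxyphenol | COc1cccc(O)c1OC | starting material
9 | 1,2-dimethoxy-3-(methoxymethoxy)benzene | COCOc1cccc(OC)c1OC | intermediate
10 | 2-[3,4-dimethoxy-5-(methoxymethoxy)phenyl]-4,4,5,5-tetramethyl-1,3,2-dioxaborolane | COCOc1cc(B2OC(C)(C)C(C)(C)O2)cc(OC)c1OC | intermediate
11 | [3,4-dimethoxy-5-(methoxymethoxy)phenyl]boronic acid | COCOc1cc(B(O)O)cc(OC)c1OC | intermediate
12 | (2S)-2-[3,4-dimethoxy-5-(methoxymethoxy)phenyl]-6-[(2E)-3,7-dimethylocta-2,6-dienyl]-5,7-bis(methoxymethoxy)chroman-4-one | COc1cc([C@@H]2CC(=O)c3c(cc(OCOC)c(C/C=C(\C)CCC=C(C)C)c3OCOC)O2)cc(OCOC)c1OC | intermediate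
13 | (2S)-6-[(2E)-3,7-dimethylocta-2,6-dienyl]-5,7-dihydroxy-2-(3-hydroxy-4,5-dimethoxyphenyl)chroman-4-one | COc1cc([C@@H]2CC(=O)c3c(cc(O)c(C/C=C(\C)CCC=C(C)C)c3O)O2)cc(O)c1OC | target

Total step count: 8. Longest linear sequence: 6 steps (steps 1, 2, 3, 4, 7, 8).

Steps most likely to fail

Step 4. Zinc insertion into the hindered, electron-rich aryl iodide may be slow. The arylzinc may be protonated to the deiodinated chromone before it couples, and the allyl partner may homocouple. The fallback sets out from 4. Palladium-catalysed stannylation with hexabutylditin (Pd(PPh3)4, toluene, reflux) gives the isolable aryl nucleophile 5,7-bis(methoxymethoxy)-6-(tributylstannyl)-4H-chromen-4-one F1. A Stille coupling of this stannane with 5 (Pd2(dba)3, AsPh3, THF, 50 °C) forms the same bond through the same geometry-retaining η3-geranyl palladium species and comes back to the route at 7.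

Step 7. Insertion of the electron-rich 5-alkoxychromone may be slow, so that protodeboronation of 11 overtakes the addition, and facial selectivity may erode if the temperature has to be raised. The fallback sets out from 7 and 11 and obtains the stereocentre by kinetic resolution instead of asymmetric bond formation. An achiral conjugate addition (Pd(OCOCF3)2, 2,2'-bipyridine, 1,2-dichloroethane/H2O, 60 °C) gives racemic 2-[3,4-dimethoxy-5-(methoxymethoxy)phenyl]-6-geranyl-5,7-bis(methoxymethoxy)chroman-4-one F2. Noyori–Ikariya transfer hydrogenation (RuCl(p-cymene)[(R,R)-TsDPEN], HCO2H/Et3N, EtOAc, rt) should reduce the (2R)-ketone faster, to the cis-(2R,4R)-flavan-4-ol F3. The unreacted (2S)-ketone is separated by chromatography, and the fallback comes back to the route at 12.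

Step 2. Attack at C8 or double iodination may compete with iodination at C6. The fallback sets out from 1 and avoids the halide altogether. Dehydrative Friedel–Crafts geranylation with geraniol on acidic Al2O3 (1,2-dichloroethane, reflux) favours the carbon between two free hydroxyl groups. After separation from the C8 isomer it gives 6-[(2E)-3,7-dimethylocta-2,6-dienyl]-5,7-dihydroxy-4H-chromen-4-one F4. Double protection (NaH, MOMCl, DMF) comes back to the route at 7.

Further compounds
F1 | step 4 | 5,7-bis(methoxymethoxy)-6-(tributylstannyl)-4H-chromen-4-one | CCCC[Sn](CCCC)(CCCC)c1c(OCOC)cc2occc(=O)c2c1OCOC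
F2 | step 7 | racemic 2-[3,4-dimethoxy-5-(methoxymethoxy)phenyl]-6-[(2E)-3,7-dimethylocta-2,6-dienyl]-5,7-bis(methoxymethoxy)chroman-4-one | COc1cc(C2CC(=O)c3c(cc(OCOC)c(C/C=C(\C)CCC=C(C)C)c3OCOC)O2)cc(OCOC)c1OC
F3 | step 7 | (2R,4R)-2-[3,4-dimethoxy-5-(methoxymethoxy)phenyl]-6-[(2E)-3,7-dimethylocta-2,6-dienyl]-5,7-bis(methoxymethoxy)chroman-4-ol | COc1cc([C@H]2C[C@@H](O)c3c(cc(OCOC)c(C/C=C(\C)CCC=C(C)C)c3OCOC)O2)cc(OCOC)c1OC
F4 | step 2 | 6-[(2E)-3,7-dimethylocta-2,6-dienyl]-5,7-dihydroxy-4H-chromen-4-one | O=c1ccoc2cc(O)c(C/C=C(\C)CCC=C(C)C)c(O)c12
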